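**Retrosynthetic overview**
1. Target 21 ← bis-silyl ether 20 ← enantioselective rhodium-catalysed 1,4-addition of ring-B boronic acid 14 to 7-silyloxy-8-prenylchromone 19; this makes the C2–aryl bond and sets (2S), with rings A and C arriving together as the chromone.
2. Chromone 19 ← 7-hydroxychromone 15 by O-(1,1-dimethylpropargyl)ation, semihydrogenation and an ortho-Claisen shift of the resulting 1,1-dimethylallyl ether to C8.
3. Boronic acid 14 ← chromene aldehyde 6: the formyl carbon becomes C1' of the side chain (Wittig homologation, isopropenyl addition, oxidation, CBS reduction sets 2'R), then Cl → B at C6.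
4. Key disconnection: the pyran ring of the chromene is annulated onto ring B in one pot, C4–C4a by Suzuki coupling at C4a–Br and O1–C8a by intramolecular SNAr at C8a–F. The enabling feature is that O1 and C4 sit on the adjacent ring-B carbons C8a and C4a, and C8a is ortho to C8, the carbon that carries the side chain; C8 is therefore carried as a formyl group that activates C8a–F, and the cis C3=C4 bond is supplied as a (Z)-alkenylboronate whose tertiary oxygen becomes O1.
5. Ring order: ring B (commercial arene) → pyran ring of the chromene (step 2) → rings A and C (commercial chromone) attached in step 13, where the ring-C stereocentre is created.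

Key step: step 2

Remark: locants O1–C8a are those of the 2H-chromene fused to ring B, and C1'–C4' those of the 2-hydroxy-3-methylbut-3-enyl chain; 3-bromo-5-chloro-2-fluorobenzaldehyde is taken to be a catalogue compound.

**Step 1**
Reactants: 1 [(2-methylbut-3-yn-2-yl)oxy]trimethylsilane
Product: 2 (Z)-trimethyl{[2-methyl-4-(4,4,5,5-tetramethyl-1,3,2-dioxaborolan-2-yl)but-3-en-2-yl]oxy}silane
Conditions: HBpin, [RhCl(cod)]2 (1.5 mol%), P(i-Pr)3 (6 mol%), Et3N, cyclohexane, rt
Reagents that add atoms: pinacolborane, [H]B1OC(C)(C)C(C)(C)O1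
Why: Rhodium-catalysed trans-hydroboration of a terminal alkyne (vinylidene pathway) places boron on the terminal carbon anti to the added hydrogen, so the (Z)-alkenylboronate with the cis geometry of the later C3=C4 bond should form, and the O-silyl group keeps the tertiary alcohol from consuming pinacolborane.

**Step 2**
Reactants: 3 3-bromo-5-chloro-2-fluorobenzaldehyde; 2 (Z)-trimethyl{[2-methyl-4-(4,4,5,5-tetramethyl-1,3,2-dioxaborolan-2-yl)but-3-en-2-yl]oxy}silane
Product: 6 6-chloro-2,2-dimethyl-2H-chromene-8-carbaldehyde, via Z-alkenyl silyl ether 4 (not isolated), via fluoro alcohol 5 (not isolated)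
Conditions: PdCl2(dppf) (5 mol%), CsF (4 equiv), 1,4-dioxane/DMF, 80 °C then 110 °C
Reagents that add atoms: none
Why: Zerovalent palladium inserts into the C4a–Br bond of 3, and transmetalation with fluoride-activated boronate 2 followed by reductive elimination with retention of the Z geometry forms C4–C4a and gives silyl ether 4. Fluoride then cleaves the tertiary trimethylsilyl ether, and the cesium alkoxide of 5, held next to C8a by the cis alkene, adds to C8a to give a Meisenheimer adduct stabilised by the ortho formyl group at C8 and expels fluoride, which forms O1–C8a. The closest known reaction type is the one-pot Suzuki–Miyaura coupling/intramolecular SNAr etherification used to make dibenzofurans from ortho-fluoro haloarenes and 2-hydroxyphenylboron reagents. The pyran ring closes by intramolecular SNAr, a 6-exo-trig addition of O1 to the arene carbon followed by loss of fluoride. No stereocentre is formed; the only stereochemical demand is the Z alkene, which is fixed in reagent 2. The step needs site selectivity among three carbon–halogen bonds and between the internal alkoxide and external nucleophiles, and this is secured by the order Br > Cl >> F in oxidative addition, by the formyl group that activates only the fluorine-bearing carbon, and by anhydrous fluoride as the sole base.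

**Step 3**
Reactants: 6 6-chloro-2,2-dimethyl-2H-chromene-8-carbaldehyde
Product: 8 2-(6-chloro-2,2-dimethyl-2H-chromen-8-yl)acetaldehyde, via enol ether 7 (not isolated)
Conditions: Ph3P(CH2OMe)Cl, KN(SiMe3)2, THF, 0 °C to rt; then 2 M HCl, THF, rt; crude aldehyde used at once
Reagents that add atoms: (methoxymethyl)triphenylphosphonium chloride, COC[P+](c1ccccc1)(c1ccccc1)c1ccccc1.[Cl-]; water, O
Why: Wittig methoxymethylenation followed by acid hydrolysis of enol ether 7 is the standard one-carbon homologation of an aryl aldehyde to an arylacetaldehyde, which turns the former SNAr-activating formyl carbon into C1' of the side chain, and the chlorine-deactivated chromene should tolerate dilute aqueous acid at room temperature.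

**Step 4**
Reactants: 8 2-(6-chloro-2,2-dimethyl-2H-chromen-8-yl)acetaldehyde
Product: 9 rac-1-(6-chloro-2,2-dimethyl-2H-chromen-8-yl)-3-methylbut-3-en-2-ol
Conditions: CH2=C(CH3)MgBr, THF, −78 °C; aq. NH4Cl
Reagents that add atoms: isopropenylmagnesium bromide, CC(=C)[Mg]Br
Why: 1,2-Addition of an alkenyl Grignard reagent to an aldehyde at low temperature, where addition should outrun enolisation of the arylacetaldehyde, gives the racemic allylic alcohol; no stereocontrol is sought because the carbinol is re-set in step 6.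

**Step 5**
Reactants: 9 rac-1-(6-chloro-2,2-dimethyl-2H-chromen-8-yl)-3-methylbut-3-en-2-ol
Product: 10 1-(6-chloro-2,2-dimethyl-2H-chromen-8-yl)-3-methylbut-3-en-2-one
Conditions: Dess–Martin periodinane, NaHCO3, CH2Cl2, 0 °C; used without storage
Reagents that add atoms: none
Why: Dess–Martin oxidation of a secondary allylic alcohol under buffered, non-basic conditions should give the isopropenyl ketone without conjugate addition or double-bond migration.

**Step 6**
Reactants: 10 1-(6-chloro-2,2-dimethyl-2H-chromen-8-yl)-3-methylbut-3-en-2-one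
Product: 11 (2R)-1-(6-chloro-2,2-dimethyl-2H-chromen-8-yl)-3-methylbut-3-en-2-ol
Conditions: (S)-Me-CBS oxazaborolidine (20 mol%), catecholborane, toluene, −78 °C
Reagents that add atoms: none
Why: Corey–Bakshi–Shibata reduction, in which the ketone should bind the (S)-oxazaborolidine with the isopropenyl group as the large and the benzylic CH2 as the small substituent, so that hydride is delivered to the face giving the (R)-carbinol (the same sense as acetophenone to (R)-1-phenylethanol), while catecholborane at −78 °C reduces the enone in 1,2-fashion only.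

**Step 7**
Reactants: 11 (2R)-1-(6-chloro-2,2-dimethyl-2H-chromen-8-yl)-3-methylbut-3-en-2-ol
Product: 12 tert-butyl{[(2R)-1-(6-chloro-2,2-dimethyl-2H-chromen-8-yl)-3-methylbut-3-en-2-yl]oxy}dimethylsilane
Conditions: TBSCl, imidazole, DMF, rt
Reagents that add atoms: tert-butyldimethylsilyl chloride, CC(C)(C)[Si](C)(C)Cl
Why: Standard silylation of a secondary alcohol, which masks the allylic alcohol against palladium-mediated ionisation and against the boron reagents of step 8.

**Step 8**
Reactants: 12 tert-butyl{[(2R)-1-(6-chloro-2,2-dimethyl-2H-chromen-8-yl)-3-methylbut-3-en-2-yl]oxy}dimethylsilane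
Product: 14 {8-[(2R)-2-(tert-butyldimethylsilyloxy)-3-methylbut-3-en-1-yl]-2,2-dimethyl-2H-chromen-6-yl}boronic acid, via pinacol boronate 13 (not isolated)
Conditions: B2pin2, Pd2(dba)3 (2 mol%), XPhos (8 mol%), KOAc, 1,4-dioxane, 100 °C; then NaIO4, NH4OAc, acetone/H2O, rt
Reagents that add atoms: bis(pinacolato)diboron, CC1(C)OB(OC1(C)C)B1OC(C)(C)C(C)(C)O1; water, O
Why: Miyaura borylation of an electron-rich aryl chloride with an XPhos-ligated palladium catalyst, followed by periodate cleavage of the pinacol ester (periodate alone does not attack the alkenes), should give the free boronic acid needed for base-free rhodium catalysis.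

**Step 9**
Reactants: 15 7-hydroxy-4H-chromen-4-one
Product: 16 7-[(2-methylbut-3-yn-2-yl)oxy]-4H-chromen-4-one
Conditions: 3-chloro-3-methylbut-1-yne, DBU, CuCl2 (cat.), MeCN, 0 °C
Reagents that add atoms: 3-chloro-3-methylbut-1-yne, C#CC(C)(C)Cl
Why: Copper-catalysed O-alkylation of a phenol with a tertiary propargylic chloride gives the 1,1-dimethylpropargyl aryl ether under a mild amine base that leaves the chromone intact.

**Step 10**
Reactants: 16 7-[(2-methylbut-3-yn-2-yl)oxy]-4H-chromen-4-one
Product: 17 7-[(2-methylbut-3-en-2-yl)oxy]-4H-chromen-4-one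
Conditions: H2 (1 atm), Pd/CaCO3 poisoned with Pb(OAc)2, quinoline, EtOAc, rt
Reagents that add atoms: none
Why: Lindlar semihydrogenation stops at the alkene and should leave the chromone C2=C3 bond, a vinylogous ester, untouched.

**Step 11**
Reactants: 17 7-[(2-methylbut-3-en-2-yl)oxy]-4H-chromen-4-one
Product: 18 7-hydroxy-8-(3-methylbut-2-en-1-yl)-4H-chromen-4-one
Conditions: PhNEt2, 150 °C
Reagents that add atoms: none
Why: Aromatic Claisen rearrangement of the 1,1-dimethylallyl ether inverts the allyl unit to a linear prenyl group and should go to C8, not C6, because the C7–C8 bond of the benzopyranone has the higher double-bond character, as with 7-allyloxy-coumarins and -chromones.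

**Step 12**
Reactants: 18 7-hydroxy-8-(3-methylbut-2-en-1-yl)-4H-chromen-4-one
Product: 19 7-(tert-butyldimethylsilyloxy)-8-(3-methylbut-2-en-1-yl)-4H-chromen-4-one
Conditions: TBSCl, imidazole, DMF, rt
Reagents that add atoms: tert-butyldimethylsilyl chloride, CC(C)(C)[Si](C)(C)Cl
Why: Silylation of the phenol keeps the chromone electrophilic in step 13 (no phenoxide) and gives a group that leaves together with the side-chain silyl ether at the end.

**Step 13**
Reactants: 14 {8-[(2R)-2-(tert-butyldimethylsilyloxy)-3-methylbut-3-en-1-yl]-2,2-dimethyl-2H-chromen-6-yl}boronic acid; 19 7-(tert-butyldimethylsilyloxy)-8-(3-methylbut-2-en-1-yl)-4H-chromen-4-one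
Product: 20 (2S)-7-(tert-butyldimethylsilyloxy)-2-{8-[(2R)-2-(tert-butyldimethylsilyloxy)-3-methylbut-3-en-1-yl]-2,2-dimethyl-2H-chromen-6-yl}-8-(3-methylbut-2-en-1-yl)-2,3-dihydro-4H-chromen-4-one
Conditions: [Rh(OH)(cod)]2 (3 mol%), (S)-MeO-F12-BIPHEP (7 mol%), toluene/H2O (10:1), 50 °C
Reagents that add atoms: none
Why: Hayashi–Miyaura rhodium-catalysed asymmetric 1,4-addition of an arylboronic acid to a chromone, in which the aryl–rhodium species carrying the (S)-configured electron-poor bisphosphine should add to the C2 face that gives the (2S)-flavanone (catalyst control, same sense as (S)-BINAP on cyclohexenone, to be confirmed by circular dichroism and the ligand antipode used otherwise), while base-free aqueous conditions protonate the rhodium enolate without opening ring C and the remote (R)-carbinol has no say in the facial choice.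

**Step 14**
Reactants: 20 (2S)-7-(tert-butyldimethylsilyloxy)-2-{8-[(2R)-2-(tert-butyldimethylsilyloxy)-3-methylbut-3-en-1-yl]-2,2-dimethyl-2H-chromen-6-yl}-8-(3-methylbut-2-en-1-yl)-2,3-dihydro-4H-chromen-4-one
Product: 21 (2S)-7-hydroxy-2-{8-[(2R)-2-hydroxy-3-methylbut-3-en-1-yl]-2,2-dimethyl-2H-chromen-6-yl}-8-(3-methylbut-2-en-1-yl)-2,3-dihydro-4H-chromen-4-one
Conditions: HF·pyridine, pyridine, THF, 0 °C to rt
Reagents that add atoms: none
Why: Fluoride cleaves the aryl and the secondary alkyl silyl ether under buffered, slightly acidic conditions that should neither epimerise C2 by retro-oxa-Michael ring opening nor cyclise the 8-prenyl-7-phenol nor ionise the allylic alcohol.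

**Compound list**
1 | [(2-methylbut-3-yn-2-yl)oxy]trimethylsilane | C#CC(C)(C)O[Si](C)(C)C | starting material
2 | (Z)-trimethyl{[2-methyl-4-(4,4,5,5-tetramethyl-1,3,2-dioxaborolan-2-yl)but-3-en-2-yl]oxy}silane | CC(C)(O[Si](C)(C)C)/C=C\B1OC(C)(C)C(C)(C)O1 | intermediate
3 | 3-bromo-5-chloro-2-fluorobenzaldehyde | O=Cc1cc(Cl)cc(Br)c1F | starting material
4 | (Z)-5-chloro-2-fluoro-3-[3-methyl-3-(trimethylsilyloxy)but-1-en-1-yl]benzaldehyde | CC(C)(O[Si](C)(C)C)/C=C\c1cc(Cl)cc(C=O)c1F | intermediate
5 | (Z)-5-chloro-2-fluoro-3-(3-hydroxy-3-methylbut-1-en-1-yl)benzaldehyde (present as its cesium alkoxide) | CC(C)(O)/C=C\c1cc(Cl)cc(C=O)c1F | intermediate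
6 | 6-chloro-2,2-dimethyl-2H-chromene-8-carbaldehyde | CC1(C)C=Cc2cc(Cl)cc(C=O)c2O1 | intermediate
7 | 6-chloro-8-(2-methoxyethenyl)-2,2-dimethyl-2H-chromene (E/Z mixture) | COC=Cc1cc(Cl)cc2C=CC(C)(C)Oc12 | intermediate
8 | 2-(6-chloro-2,2-dimethyl-2H-chromen-8-yl)acetaldehyde | O=CCc1cc(Cl)cc2C=CC(C)(C)Oc12 | intermediate
9 | rac-1-(6-chloro-2,2-dimethyl-2H-chromen-8-yl)-3-methylbut-3-en-2-ol | C=C(C)C(O)Cc1cc(Cl)cc2C=CC(C)(C)Oc12 | intermediate
10 | 1-(6-chloro-2,2-dimethyl-2H-chromen-8-yl)-3-methylbut-3-en-2-one | C=C(C)C(=O)Cc1cc(Cl)cc2C=CC(C)(C)Oc12 | intermediate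
11 | (2R)-1-(6-chloro-2,2-dimethyl-2H-chromen-8-yl)-3-methylbut-3-en-2-ol | C=C(C)[C@H](O)Cc1cc(Cl)cc2C=CC(C)(C)Oc12 | intermediate
12 | tert-butyl{[(2R)-1-(6-chloro-2,2-dimethyl-2H-chromen-8-yl)-3-methylbut-3-en-2-yl]oxy}dimethylsilane | C=C(C)[C@H](O[Si](C)(C)C(C)(C)C)Cc1cc(Cl)cc2C=CC(C)(C)Oc12 | intermediate
13 | tert-butyl{[(2R)-1-[2,2-dimethyl-6-(4,4,5,5-tetramethyl-1,3,2-dioxaborolan-2-yl)-2H-chromen-8-yl]-3-methylbut-3-en-2-yl]oxy}dimethylsilane | C=C(C)[C@H](O[Si](C)(C)C(C)(C)C)Cc1cc(B3OC(C)(C)C(C)(C)O3)cc2C=CC(C)(C)Oc12 | intermediate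
14 | {8-[(2R)-2-(tert-butyldimethylsilyloxy)-3-methylbut-3-en-1-yl]-2,2-dimethyl-2H-chromen-6-yl}boronic acid | C=C(C)[C@H](O[Si](C)(C)C(C)(C)C)Cc1cc(B(O)O)cc2C=CC(C)(C)Oc12 | intermediate
15 | 7-hydroxy-4H-chromen-4-one | O=c1ccoc2cc(O)ccc12 | starting material
16 | 7-[(2-methylbut-3-yn-2-yl)oxy]-4H-chromen-4-one | C#CC(C)(C)Oc1ccc2c(=O)ccoc2c1 | intermediate
17 | 7-[(2-methylbut-3-en-2-yl)oxy]-4H-chromen-4-one | C=CC(C)(C)Oc1ccc2c(=O)ccoc2c1 | intermediate
18 | 7-hydroxy-8-(3-methylbut-2-en-1-yl)-4H-chromen-4-one | CC(C)=CCc1c(O)ccc2c(=O)ccoc12 | intermediate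
19 | 7-(tert-butyldimethylsilyloxy)-8-(3-methylbut-2-en-1-yl)-4H-chromen-4-one | CC(C)=CCc1c(O[Si](C)(C)C(C)(C)C)ccc2c(=O)ccoc12 | intermediate
20 | (2S)-7-(tert-butyldimethylsilyloxy)-2-{8-[(2R)-2-(tert-butyldimethylsilyloxy)-3-methylbut-3-en-1-yl]-2,2-dimethyl-2H-chromen-6-yl}-8-(3-methylbut-2-en-1-yl)-2,3-dihydro-4H-chromen-4-one | C=C(C)[C@H](O[Si](C)(C)C(C)(C)C)Cc1cc([C@@H]2CC(=O)c3ccc(O[Si](C)(C)C(C)(C)C)c(CC=C(C)C)c3O2)cc2c1OC(C)(C)C=C2 | intermediate
21 | (2S)-7-hydroxy-2-{8-[(2R)-2-hydroxy-3-methylbut-3-en-1-yl]-2,2-dimethyl-2H-chromen-6-yl}-8-(3-methylbut-2-en-1-yl)-2,3-dihydro-4H-chromen-4-one (CNP0104040.1) | C=C(C)[C@H](O)Cc1cc([C@@H]2CC(=O)c3ccc(O)c(CC=C(C)C)c3O2)cc2c1OC(C)(C)C=C2 | target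

**Totals**
Total step count: 14. Longest linear sequence: 10 steps (steps 1–8, 13, 14).

**Steps most likely to fail**

(1) Step 2, the tandem coupling/ring closure. The SNAr closure of 5 may lag behind the coupling, the alkenyl unit may isomerise from Z to E before closure (the E isomer cannot cyclise), or the hindered boronate 2 may protodeboronate. The fallback closes the pyran ring from a phenol by known chemistry and sets out from 3. SNAr with KOH in DMSO/H2O at the formyl-activated fluorine gives 3-bromo-5-chloro-2-hydroxybenzaldehyde F1. A Heck reaction of F1 with 2-methylbut-3-en-2-ol (Pd(OAc)2, P(o-tol)3, Et3N, DMF, 100 °C) gives (E)-5-chloro-2-hydroxy-3-(3-hydroxy-3-methylbut-1-en-1-yl)benzaldehyde F2. Heating F2 with catalytic pyridinium p-toluenesulfonate in toluene ionises the tertiary allylic alcohol, and the phenol closes the ring through the allyl cation/o-quinone methide, whatever the alkene geometry. The fallback comes back to the route at 6.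

(2) Step 13, the asymmetric 1,4-addition. Aryl transfer to the electron-rich 7-silyloxychromone may be slowed by the bisphosphine, so that protodeboronation of 14 wins, or the facial selectivity may be poor. The fallback sets out from 14 and 19. The addition is run with the more active ligand-free catalyst [Rh(OH)(cod)]2 in dioxane/H2O at 60 °C to give the C2-epimeric mixture of the bis-silyl flavanone F3. Kinetic resolution by Noyori transfer hydrogenation (RuCl[(R,R)-TsDPEN](p-cymene), HCO2H/Et3N, EtOAc) should then reduce the (2R)-epimer preferentially to the (2R,4R)-cis-flavan-4-ol F4, which is separated by chromatography. The unreacted (2S)-epimer is 20, where the fallback comes back to the route.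

(3) Step 6, the CBS reduction. The catalyst may discriminate poorly between the benzylic CH2 and the isopropenyl group, or enone 10 may condense with itself (Michael addition of the benzylic enolate) before it is reduced.

**Further compounds**
F1 | step 2 | 3-bromo-5-chloro-2-hydroxybenzaldehyde | O=Cc1cc(Cl)cc(Br)c1O
F2 | step 2 | (E)-5-chloro-2-hydroxy-3-(3-hydroxy-3-methylbut-1-en-1-yl)benzaldehyde | CC(C)(O)/C=C/c1cc(Cl)cc(C=O)c1O
F3 | step 13 | 7-(tert-butyldimethylsilyloxy)-2-{8-[(2R)-2-(tert-butyldimethylsilyloxy)-3-methylbut-3-en-1-yl]-2,2-dimethyl-2H-chromen-6-yl}-8-(3-methylbut-2-en-1-yl)-2,3-dihydro-4H-chromen-4-one, mixture of C2 epimers | C=C(C)[C@H](O[Si](C)(C)C(C)(C)C)Cc1cc(C2CC(=O)c3ccc(O[Si](C)(C)C(C)(C)C)c(CC=C(C)C)c3O2)cc2c1OC(C)(C)C=C2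
F4 | step 13 | (2R,4R)-7-(tert-butyldimethylsilyloxy)-2-{8-[(2R)-2-(tert-butyldimethylsilyloxy)-3-methylbut-3-en-1-yl]-2,2-dimethyl-2H-chromen-6-yl}-8-(3-methylbut-2-en-1-yl)-3,4-dihydro-2H-chromen-4-ol | C=C(C)[C@H](O[Si](C)(C)C(C)(C)C)Cc1cc([C@H]2C[C@@H](O)c3ccc(O[Si](C)(C)C(C)(C)C)c(CC=C(C)C)c3O2)cc2c1OC(C)(C)C=C2
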